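The route disconnects both rings of the trans-decalin at C4–C5 and C9–C10. The feature exploited is the array C4, C5, C10, C9 in rings A and B together with the C8=C17 exocyclic methylene next to C9: this is the fold of an acyclic chain whose last alkene is an allylsilane. One Lewis-acid opening of a C3–C4 epoxide should close rings A and B, set four stereocentres and leave the methylene by loss of silicon. The precursor is an acyclic (3R,4S)-epoxide with a silyloxymethyl group cis to the chain, an E C5=C10 alkene and a C8=C9 allylsilane in which C7 and C11 are cis; C13 comes from (R)-citronellol.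

Key step: step 16

Assumption (chemistry): C15 is carried as a tert-butyldimethylsilyl ether, not as an ester, until step 19, because two hydride reductions and a hydride-based desulfonylation precede the cyclisation; both primary carbons are then oxidised together.

Remark on numbering: labdane numbering (C1–C20) is used for skeleton atoms in every compound; labdane is only a numbering frame and all configurations are given explicitly. The target is (4R,5S,9S,10S,13R): the CO2Me on C4 is axial and syn to the C10 methyl, and the C9 side chain is axial and anti to it.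

Remark on geometry: the allylsilane alkene with C7 and C11 cis is E by the sequence rule (CH2Si outranks CH2C and CH2O) and Z in the bromide (CH2Br outranks CH2Si). The oxirane needed is (3R,4S) in labdane numbering, which is (2S,3R) in oxirane numbering.

Step 1
Reactants: 1 geranyl bromide
Product: 2 geranyl phenyl sulfone
Conditions: PhSO2Na, DMF, rt
Reagents that add atoms: sodium benzenesulfinate, [Na+].[O-]S(=O)c1ccccc1
Why: SN2 S-alkylation of the sulfinate at the primary allylic bromide should give the sulfone with the E alkene unchanged, and the sulfonyl group later acidifies C6 for the fragment union.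

Step 2
Reactants: 2 geranyl phenyl sulfone
Product: 3 racemic 6,7-epoxygeranyl phenyl sulfone
Conditions: mCPBA (1.0 equiv), NaHCO3, CH2Cl2, 0 °C
Reagents that add atoms: mCPBA, O=C(OO)c1cccc(Cl)c1
Why: Prilezhaev epoxidation should select the electron-rich terminal alkene because the C5=C10 alkene is deactivated by the allylic sulfonyl group, and the racemic stereocentre is destroyed in step 3.

Step 3
Reactants: 3 racemic 6,7-epoxygeranyl phenyl sulfone
Product: 5 (4E)-4-methyl-6-(phenylsulfonyl)hex-4-enal, via diol 4 (not isolated)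
Conditions: H5IO6, THF/H2O, 0 °C to rt
Reagents that add atoms: water, O
Why: Acid-mediated hydration of the epoxide followed in the same flask by periodate glycol cleavage (Malaprade reaction) should release the C3 aldehyde and acetone without touching the sulfone or the alkene.

Step 4
Reactants: 5 (4E)-4-methyl-6-(phenylsulfonyl)hex-4-enal
Product: 6 ethyl (2Z,6E)-2,6-dimethyl-8-(phenylsulfonyl)octa-2,6-dienoate
Conditions: (CF3CH2O)2P(O)CH(CH3)CO2Et, KN(SiMe3)2, 18-crown-6, THF, −78 °C
Reagents that add atoms: ethyl 2-[bis(2,2,2-trifluoroethoxy)phosphoryl]propanoate, CCOC(=O)C(C)P(=O)(OCC(F)(F)F)OCC(F)(F)F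
Why: Still–Gennari olefination with the preformed potassium phosphonate should give the Z trisubstituted enoate under kinetic control, which places the future C19 carbon cis to C2, and no free base is left to deprotonate the sulfone.

Step 5
Reactants: 6 ethyl (2Z,6E)-2,6-dimethyl-8-(phenylsulfonyl)octa-2,6-dienoate
Product: 7 (2Z,6E)-2,6-dimethyl-8-(phenylsulfonyl)octa-2,6-dien-1-ol
Conditions: iBu2AlH, CH2Cl2, −78 °C; aq. KNaC4H4O6
Reagents that add atoms: none
Why: 1,2-Reduction of the conjugated ester by the aluminium hydride should give the Z allylic alcohol while the sulfone and both alkene geometries are untouched.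

Step 6
Reactants: 8 (R)-citronellol
Product: 9 (R)-citronellol tert-butyldimethylsilyl ether
Conditions: TBSCl, imidazole, DMF, rt
Reagents that add atoms: tert-butyldimethylsilyl chloride, CC(C)(C)[Si](C)(C)Cl
Why: Imidazole-promoted silyl ether formation masks C15 at the alcohol oxidation level so that it survives every later hydride and organometallic step.

Step 7
Reactants: 9 (R)-citronellol tert-butyldimethylsilyl ether
Product: 11 (4R)-6-[(tert-butyldimethylsilyl)oxy]-4-methylhexanal, via ozonide 10 (not isolated)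
Conditions: O3, CH2Cl2, −78 °C; then PPh3, −78 °C to rt
Reagents that add atoms: ozone, [O-][O+]=O
Why: Ozonolysis with reductive work-up should cleave the only alkene to the C9 aldehyde, and the C13 stereocentre is remote from the carbonyl and cannot epimerise.

Step 8
Reactants: 12 methyl bis(2,2,2-trifluoroethyl)phosphonoacetate; 13 (iodomethyl)trimethylsilane
Product: 15 methyl 2-[bis(2,2,2-trifluoroethoxy)phosphoryl]-3-(trimethylsilyl)propanoate, via sodium enolate 14 (not isolated)
Conditions: NaH, THF, 0 °C; then DMSO, 60 °C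
Reagents that add atoms: none
Why: C-alkylation of the stabilised phosphonoacetate anion by the primary iodide (SN2 enolate alkylation) should introduce the silylmethyl group that becomes C17 and its silicon.

Step 9
Reactants: 15 methyl 2-[bis(2,2,2-trifluoroethoxy)phosphoryl]-3-(trimethylsilyl)propanoate; 11 (4R)-6-[(tert-butyldimethylsilyl)oxy]-4-methylhexanal
Product: 17 methyl (2E,6R)-8-[(tert-butyldimethylsilyl)oxy]-6-methyl-2-[(trimethylsilyl)methyl]oct-2-enoate, via potassium enolate 16 (not isolated)
Conditions: KN(SiMe3)2, 18-crown-6, THF, −78 °C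
Reagents that add atoms: none
Why: Still–Gennari olefination with the α-substituted reagent should give the trisubstituted enoate with the ester carbon (C7) cis to the C11 chain, and this geometry later fixes C9.

Step 10
Reactants: 17 methyl (2E,6R)-8-[(tert-butyldimethylsilyl)oxy]-6-methyl-2-[(trimethylsilyl)methyl]oct-2-enoate
Product: 18 (2E,6R)-8-[(tert-butyldimethylsilyl)oxy]-6-methyl-2-[(trimethylsilyl)methyl]oct-2-en-1-ol
Conditions: iBu2AlH, CH2Cl2, −78 °C; aq. KNaC4H4O6
Reagents that add atoms: none
Why: 1,2-Reduction of the conjugated ester gives the allylic alcohol while the silyl ether, the allylsilane and the alkene geometry survive the neutral tartrate work-up.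

Step 11
Reactants: 18 (2E,6R)-8-[(tert-butyldimethylsilyl)oxy]-6-methyl-2-[(trimethylsilyl)methyl]oct-2-en-1-ol
Product: 19 {[(3R,6Z)-8-bromo-3-methyl-7-[(trimethylsilyl)methyl]oct-6-en-1-yl]oxy}(tert-butyl)dimethylsilane
Conditions: CBr4, PPh3, 2,6-lutidine, CH2Cl2, 0 °C
Reagents that add atoms: tetrabromomethane, BrC(Br)(Br)Br
Why: Appel bromination replaces the primary allylic hydroxyl by SN2 displacement of an alkoxyphosphonium ion under near-neutral conditions, which should spare the acid-sensitive allylsilane and keep C7 cis to C11.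

Step 12
Reactants: 7 (2Z,6E)-2,6-dimethyl-8-(phenylsulfonyl)octa-2,6-dien-1-ol; 19 {[(3R,6Z)-8-bromo-3-methyl-7-[(trimethylsilyl)methyl]oct-6-en-1-yl]oxy}(tert-butyl)dimethylsilane
Product: 21 (2Z,6E,10E,14R)-16-[(tert-butyldimethylsilyl)oxy]-2,6,14-trimethyl-8-(phenylsulfonyl)-10-[(trimethylsilyl)methyl]hexadeca-2,6,10-trien-1-ol, via dilithio sulfone 20 (not isolated)
Conditions: n-BuLi (2.05 equiv), THF/DMPU, −78 °C; then 19, −78 to −30 °C; then H2O
Reagents that add atoms: none
Why: Alkylation of an α-sulfonyl carbanion (sulfone-based allyl–allyl coupling): the second equivalent of base makes the C6 carbanion beside the lithium alkoxide, and the carbanion should displace the primary allylic bromide at C7 by SN2 to form the C6–C7 bond, the sulfone-bearing centre forming as a mixture that step 13 erases.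

Step 13
Reactants: 21 (2Z,6E,10E,14R)-16-[(tert-butyldimethylsilyl)oxy]-2,6,14-trimethyl-8-(phenylsulfonyl)-10-[(trimethylsilyl)methyl]hexadeca-2,6,10-trien-1-ol
Product: 22 (2Z,6E,10E,14R)-16-[(tert-butyldimethylsilyl)oxy]-2,6,14-trimethyl-10-[(trimethylsilyl)methyl]hexadeca-2,6,10-trien-1-ol
Conditions: Pd(dppp)Cl2 (5 mol %), LiEt3BH (3.5 equiv), THF, 0 °C; then H2O
Reagents that add atoms: none
Why: Palladium-catalysed reductive desulfonylation of an allylic sulfone: zerovalent palladium ionises the C6–S bond and hydride is delivered to the less substituted C6 end of the allyl complex, which should keep the C5=C10 alkene in place and E, and no ester or epoxide is present to be reduced.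

Step 14
Reactants: 22 (2Z,6E,10E,14R)-16-[(tert-butyldimethylsilyl)oxy]-2,6,14-trimethyl-10-[(trimethylsilyl)methyl]hexadeca-2,6,10-trien-1-ol
Product: 23 {(2S,3R)-3-[(3E,7E,11R)-13-[(tert-butyldimethylsilyl)oxy]-3,11-dimethyl-7-[(trimethylsilyl)methyl]trideca-3,7-dien-1-yl]-2-methyloxiran-2-yl}methanol
Conditions: Ti(OiPr)4 (0.2 equiv), L-(+)-diethyl tartrate (0.25 equiv), t-BuOOH, 4 Å molecular sieves, CH2Cl2, −20 °C
Reagents that add atoms: tert-butyl hydroperoxide, CC(C)(C)OO
Why: Sharpless asymmetric epoxidation: only the allylic alcohol binds the titanium tartrate catalyst, so the C3=C4 alkene alone is oxidised, and L-(+)-diethyl tartrate should deliver oxygen to the face that gives the (2S,3R)-oxirane (C3 R, C4 S), the Z geometry placing the hydroxymethyl group cis to the chain.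

Step 15
Reactants: 23 {(2S,3R)-3-[(3E,7E,11R)-13-[(tert-butyldimethylsilyl)oxy]-3,11-dimethyl-7-[(trimethylsilyl)methyl]trideca-3,7-dien-1-yl]-2-methyloxiran-2-yl}methanol
Product: 24 the bis-silyl epoxy-diene allylsilane (cyclisation precursor)
Conditions: TBSCl, imidazole, DMF, 0 °C to rt
Reagents that add atoms: tert-butyldimethylsilyl chloride, CC(C)(C)[Si](C)(C)Cl
Why: Silyl ether formation on the primary epoxy alcohol under mildly basic conditions should leave the oxirane intact and gives a non-participating, weakly Lewis-basic group at O19.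

Step 16
Reactants: 24 the bis-silyl epoxy-diene allylsilane
Product: 25 (3R,4R,5S,9S,10S,13R)-15,19-bis[(tert-butyldimethylsilyl)oxy]labd-8(17)-en-3-ol
Conditions: MeAlCl2 (2.5 equiv), CH2Cl2, −78 °C; then aq. NaHCO3
Reagents that add atoms: none
Why: MeAlCl2 binds the oxirane oxygen, the C5=C10 alkene opens the C4–O bond from the rear as the C8=C9 allylsilane attacks the developing C10 cation through C9, and the β-silyl cation at C8 loses the silyl group to leave the C8=C17 methylene; this is a Lewis-acid-promoted epoxy-polyene (cation–olefin) cyclisation ended by an allylsilane, a known reaction class applied here to a new substrate. Ring A (bond C4–C5) closes 6-endo-trig on the C5=C10 alkene and ring B (bond C9–C10) closes 6-endo-trig on the C8=C9 alkene, each through a chair, the two additions across C5=C10 being antiperiplanar. C4 is set by inversion at the oxirane carbon fixed in step 14, so that the silyloxymethyl group cis to the chain becomes the axial C19; C5 and C10 are set by anti addition across the E alkene (trans ring fusion, C20 syn to C19); C9 is set by the allylsilane geometry, C11 cis to C7 ending axial and anti to C20; C3 is carried over and its hydroxyl ends equatorial. The step needs C4–O instead of C3–O cleavage, secured by the tertiary C4 and concerted alkene participation, and chair–chair instead of chair–boat folding, secured by the usual all-chair preference because the axial C11 chain meets only the axial hydrogens at C5 and C7. The position of the new alkene needs no choice since only C17 carries silicon, and the methyl–aluminium bond scavenges traces of HCl that would protodesilylate the terminator. Silyl ethers at O15 and O19, instead of esters, do not participate and compete only weakly for the Lewis acid.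

Step 17
Reactants: 25 (3R,4R,5S,9S,10S,13R)-15,19-bis[(tert-butyldimethylsilyl)oxy]labd-8(17)-en-3-ol
Product: 26 the C3 O-phenyl thionocarbonate of 25
Conditions: PhOC(S)Cl, pyridine, DMAP (cat.), CH2Cl2, rt to 40 °C
Reagents that add atoms: O-phenyl chlorothionoformate, S=C(Cl)Oc1ccccc1
Why: Acylation of the hindered equatorial C3 hydroxyl with an aryl chlorothionoformate (first half of the Barton–McCombie deoxygenation) runs without an alkoxide, which avoids silyl migration from O19 to O3.

Step 18
Reactants: 26 the C3 O-phenyl thionocarbonate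
Product: 27 (4R,5S,9S,10S,13R)-15,19-bis[(tert-butyldimethylsilyl)oxy]labd-8(17)-ene
Conditions: Bu3SnH, AIBN, toluene, 100 °C
Reagents that add atoms: none
Why: Barton–McCombie radical deoxygenation: the stannyl radical adds to sulfur, the C3–O bond fragments and the secondary C3 radical takes hydrogen from the stannane, which removes the C3 oxygen without touching the other stereocentres or the distant C8 methylene.

Step 19
Reactants: 27 (4R,5S,9S,10S,13R)-15,19-bis[(tert-butyldimethylsilyl)oxy]labd-8(17)-ene
Product: 28 (4R,5S,9S,10S,13R)-labd-8(17)-ene-15,19-diol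
Conditions: Bu4NF, THF, rt to 50 °C
Reagents that add atoms: none
Why: Fluoride-mediated desilylation should free both primary alcohols, the neopentyl C19 ether needing gentle warming.

Step 20
Reactants: 28 (4R,5S,9S,10S,13R)-labd-8(17)-ene-15,19-diol
Product: 30 (4R,5S,9S,10S,13R)-labd-8(17)-ene-15,19-dioic acid, via dialdehyde 29 (not isolated)
Conditions: CrO3, H2SO4, H2O, acetone, 0 °C
Reagents that add atoms: water, O
Why: Jones oxidation takes both primary alcohols through the aldehyde hydrates to the acids in one operation, the 1,1-disubstituted alkene tolerating the brief cold acidic exposure and no stereocentre being enolisable.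

Step 21
Reactants: 30 (4R,5S,9S,10S,13R)-labd-8(17)-ene-15,19-dioic acid
Product: 31 dimethyl (4R,5S,9S,10S,13R)-labd-8(17)-ene-15,19-dioate
Conditions: MeI, K2CO3, DMF, rt
Reagents that add atoms: iodomethane, CI
Why: Carboxylate O-alkylation (SN2 on iodomethane) esterifies both acids irrespective of hindrance, including the axial C19 acid that resists Fischer esterification.

Step 22
Reactants: 31 dimethyl (4R,5S,9S,10S,13R)-labd-8(17)-ene-15,19-dioate
Product: 33 (4R,5S,9S,10S,13R)-19-methoxy-19-oxolabd-8(17)-en-15-oic acid, via lithium carboxylate 32 (not isolated)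
Conditions: LiOH, THF/MeOH/H2O, rt; then 1 M HCl
Reagents that add atoms: lithium hydroxide, [Li+].[OH-]
Why: Chemoselective saponification: hydroxide should attack only the unhindered C15 ester, the axial neopentyl-type C19 ester being shielded by C20 and C6 at room temperature, and acidification gives the target.

Compound list

1 | geranyl bromide, (2E)-1-bromo-3,7-dimethylocta-2,6-diene | CC(C)=CCC/C(C)=C/CBr | starting material
2 | geranyl phenyl sulfone, {[(2E)-3,7-dimethylocta-2,6-dien-1-yl]sulfonyl}benzene | CC(C)=CCC/C(C)=C/CS(=O)(=O)c1ccccc1 | intermediate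
3 | racemic 2,2-dimethyl-3-[(3E)-3-methyl-5-(phenylsulfonyl)pent-3-en-1-yl]oxirane | CC1(C)OC1CC/C(C)=C/CS(=O)(=O)c1ccccc1 | intermediate
4 | racemic (6E)-2,6-dimethyl-8-(phenylsulfonyl)oct-6-ene-2,3-diol | CC(C)(O)C(O)CC/C(C)=C/CS(=O)(=O)c1ccccc1 | intermediate (not isolated)
5 | (4E)-4-methyl-6-(phenylsulfonyl)hex-4-enal | O=CCC/C(C)=C/CS(=O)(=O)c1ccccc1 | intermediate
6 | ethyl (2Z,6E)-2,6-dimethyl-8-(phenylsulfonyl)octa-2,6-dienoate | CCOC(=O)/C(C)=C\CC/C(C)=C/CS(=O)(=O)c1ccccc1 | intermediate
7 | (2Z,6E)-2,6-dimethyl-8-(phenylsulfonyl)octa-2,6-dien-1-ol | OC/C(C)=C\CC/C(C)=C/CS(=O)(=O)c1ccccc1 | intermediate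
8 | (R)-citronellol, (3R)-3,7-dimethyloct-6-en-1-ol | C[C@H](CCC=C(C)C)CCO | starting material
9 | tert-butyl{[(3R)-3,7-dimethyloct-6-en-1-yl]oxy}dimethylsilane | C[C@H](CCC=C(C)C)CCO[Si](C)(C)C(C)(C)C | intermediate
10 | ozonide, tert-butyl{[(3R)-5-(5,5-dimethyl-1,2,4-trioxolan-3-yl)-3-methylpentyl]oxy}dimethylsilane (both epimers at the ring carbon) | CC1(C)OOC(CC[C@@H](C)CCO[Si](C)(C)C(C)(C)C)O1 | intermediate (not isolated)
11 | (4R)-6-[(tert-butyldimethylsilyl)oxy]-4-methylhexanal | O=CCC[C@@H](C)CCO[Si](C)(C)C(C)(C)C | intermediate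
12 | methyl bis(2,2,2-trifluoroethyl)phosphonoacetate, methyl 2-[bis(2,2,2-trifluoroethoxy)phosphoryl]acetate | COC(=O)CP(=O)(OCC(F)(F)F)OCC(F)(F)F | starting material
13 | (iodomethyl)trimethylsilane | C[Si](C)(C)CI | starting material
14 | sodium enolate of 12 | [Na+].COC(=O)[CH-]P(=O)(OCC(F)(F)F)OCC(F)(F)F | intermediate (not isolated)
15 | racemic methyl 2-[bis(2,2,2-trifluoroethoxy)phosphoryl]-3-(trimethylsilyl)propanoate | COC(=O)C(C[Si](C)(C)C)P(=O)(OCC(F)(F)F)OCC(F)(F)F | intermediate
16 | potassium enolate of 15 | [K+].COC(=O)[C-](C[Si](C)(C)C)P(=O)(OCC(F)(F)F)OCC(F)(F)F | intermediate (not isolated)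
17 | methyl (2E,6R)-8-[(tert-butyldimethylsilyl)oxy]-6-methyl-2-[(trimethylsilyl)methyl]oct-2-enoate (ester carbon cis to the chain) | COC(=O)/C(C[Si](C)(C)C)=C\CC[C@@H](C)CCO[Si](C)(C)C(C)(C)C | intermediate
18 | (2E,6R)-8-[(tert-butyldimethylsilyl)oxy]-6-methyl-2-[(trimethylsilyl)methyl]oct-2-en-1-ol | OC/C(C[Si](C)(C)C)=C\CC[C@@H](C)CCO[Si](C)(C)C(C)(C)C | intermediate
19 | {[(3R,6Z)-8-bromo-3-methyl-7-[(trimethylsilyl)methyl]oct-6-en-1-yl]oxy}(tert-butyl)dimethylsilane | BrC/C(C[Si](C)(C)C)=C\CC[C@@H](C)CCO[Si](C)(C)C(C)(C)C | intermediate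
20 | dilithio derivative of 7 (lithium alkoxide and C6 carbanion) | [Li+].[Li+].[O-]C/C(C)=C\CC/C(C)=C/[CH-]S(=O)(=O)c1ccccc1 | intermediate (not isolated)
21 | (2Z,6E,10E,14R)-16-[(tert-butyldimethylsilyl)oxy]-2,6,14-trimethyl-8-(phenylsulfonyl)-10-[(trimethylsilyl)methyl]hexadeca-2,6,10-trien-1-ol (both C8 epimers; C8 is labdane C6) | OC/C(C)=C\CC/C(C)=C/C(C/C(C[Si](C)(C)C)=C\CC[C@@H](C)CCO[Si](C)(C)C(C)(C)C)S(=O)(=O)c1ccccc1 | intermediate
22 | (2Z,6E,10E,14R)-16-[(tert-butyldimethylsilyl)oxy]-2,6,14-trimethyl-10-[(trimethylsilyl)methyl]hexadeca-2,6,10-trien-1-ol | OC/C(C)=C\CC/C(C)=C/CC/C(C[Si](C)(C)C)=C\CC[C@@H](C)CCO[Si](C)(C)C(C)(C)C | intermediate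
23 | {(2S,3R)-3-[(3E,7E,11R)-13-[(tert-butyldimethylsilyl)oxy]-3,11-dimethyl-7-[(trimethylsilyl)methyl]trideca-3,7-dien-1-yl]-2-methyloxiran-2-yl}methanol | OC[C@]1(C)O[C@@H]1CC/C(C)=C/CC/C(C[Si](C)(C)C)=C\CC[C@@H](C)CCO[Si](C)(C)C(C)(C)C | intermediate
24 | tert-butyl({(2S,3R)-3-[(3E,7E,11R)-13-[(tert-butyldimethylsilyl)oxy]-3,11-dimethyl-7-[(trimethylsilyl)methyl]trideca-3,7-dien-1-yl]-2-methyloxiran-2-yl}methoxy)dimethylsilane (cyclisation precursor) | CC(C)(C)[Si](C)(C)OC[C@]1(C)O[C@@H]1CC/C(C)=C/CC/C(C[Si](C)(C)C)=C\CC[C@@H](C)CCO[Si](C)(C)C(C)(C)C | intermediate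
25 | (3R,4R,5S,9S,10S,13R)-15,19-bis[(tert-butyldimethylsilyl)oxy]labd-8(17)-en-3-ol (trans-decalin, equatorial 3-OH, axial C19 and C11, C8 methylene) | C=C1CC[C@H]2[C@@](C)(CC[C@@H](O)[C@@]2(C)CO[Si](C)(C)C(C)(C)C)[C@H]1CC[C@@H](C)CCO[Si](C)(C)C(C)(C)C | intermediate
26 | O-[(3R,4R,5S,9S,10S,13R)-15,19-bis[(tert-butyldimethylsilyl)oxy]labd-8(17)-en-3-yl] O-phenyl thiocarbonate | C=C1CC[C@H]2[C@@](C)(CC[C@@H](OC(=S)Oc3ccccc3)[C@@]2(C)CO[Si](C)(C)C(C)(C)C)[C@H]1CC[C@@H](C)CCO[Si](C)(C)C(C)(C)C | intermediate
27 | (4R,5S,9S,10S,13R)-15,19-bis[(tert-butyldimethylsilyl)oxy]labd-8(17)-ene | C=C1CC[C@H]2[C@@](C)(CCC[C@@]2(C)CO[Si](C)(C)C(C)(C)C)[C@H]1CC[C@@H](C)CCO[Si](C)(C)C(C)(C)C | intermediate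
28 | (4R,5S,9S,10S,13R)-labd-8(17)-ene-15,19-diol | C=C1CC[C@H]2[C@@](C)(CCC[C@@]2(C)CO)[C@H]1CC[C@@H](C)CCO | intermediate
29 | (4R,5S,9S,10S,13R)-labd-8(17)-ene-15,19-dial | C=C1CC[C@H]2[C@@](C)(CCC[C@@]2(C)C=O)[C@H]1CC[C@@H](C)CC=O | intermediate (not isolated)
30 | (4R,5S,9S,10S,13R)-labd-8(17)-ene-15,19-dioic acid | C=C1CC[C@H]2[C@@](C)(CCC[C@@]2(C)C(=O)O)[C@H]1CC[C@@H](C)CC(=O)O | intermediate
31 | dimethyl (4R,5S,9S,10S,13R)-labd-8(17)-ene-15,19-dioate | C=C1CC[C@H]2[C@@](C)(CCC[C@@]2(C)C(=O)OC)[C@H]1CC[C@@H](C)CC(=O)OC | intermediate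
32 | lithium (4R,5S,9S,10S,13R)-19-methoxy-19-oxolabd-8(17)-en-15-oate | [Li+].C=C1CC[C@H]2[C@@](C)(CCC[C@@]2(C)C(=O)OC)[C@H]1CC[C@@H](C)CC(=O)[O-] | intermediate (not isolated)
33 | (4R,5S,9S,10S,13R)-19-methoxy-19-oxolabd-8(17)-en-15-oic acid | C=C1CC[C@H]2[C@@](C)(CCC[C@@]2(C)C(=O)OC)[C@H]1CC[C@@H](C)CC(=O)O | target

Total step count: 22. Longest linear sequence: 16 steps (steps 1–5, then 12–22).

Steps most likely to fail

Step 16. The silyloxymethyl group withdraws electron density from C4, so heterolysis of the C4–O bond may lag behind a hydride shift or stop after ring A. Ring B may close in part through a boat, which erodes control at C9, and stray acid may protodesilylate the terminator.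

Step 14. Facial selectivity may be incomplete because Z-configured allylic alcohols are the least selective class for this epoxidation; with the remote C13 centre already present, the minor oxirane becomes a diastereomer that is hard to remove. The fallback epoxidises before the fragment union; it sets out from 7 and returns at 24.
- Sharpless epoxidation of 7 with the same tartrate gives {(2S,3R)-2-methyl-3-[(3E)-3-methyl-5-(phenylsulfonyl)pent-3-en-1-yl]oxiran-2-yl}methanol F1. This aryl sulfone has no other stereocentre, so its enantiomeric purity can be raised by recrystallisation or by chromatography on a chiral phase.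
- TBSCl/imidazole gives tert-butyl({(2S,3R)-2-methyl-3-[(3E)-3-methyl-5-(phenylsulfonyl)pent-3-en-1-yl]oxiran-2-yl}methoxy)dimethylsilane F2.
- Lithiation with one equivalent of n-BuLi at −78 °C and alkylation with 19 gives tert-butyl({(2S,3R)-3-[(3E,7E,11R)-13-[(tert-butyldimethylsilyl)oxy]-3,11-dimethyl-5-(phenylsulfonyl)-7-[(trimethylsilyl)methyl]trideca-3,7-dien-1-yl]-2-methyloxiran-2-yl}methoxy)dimethylsilane F3.
- Pd(dppp)Cl2-catalysed reduction with LiEt3BH added slowly at −30 °C then removes the sulfone and gives 24. The allyl–palladium intermediate should take up hydride much faster than the trisubstituted oxirane, whose less substituted carbon is flanked by a fully substituted one.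

Step 9. The bulky α-silylmethyl group may erode the geometric selectivity of the olefination, and any isomer carried on would later appear as the C9 epimer. The fallback fixes the geometry by a syn addition to an alkyne; it sets out from 11 and returns at 17.
- Ohira–Bestmann homologation of 11 (dimethyl (1-diazo-2-oxopropyl)phosphonate, K2CO3, MeOH) gives tert-butyldimethyl{[(3R)-3-methylhept-6-yn-1-yl]oxy}silane F4.
- n-BuLi then ClCO2Me gives methyl (6R)-8-[(tert-butyldimethylsilyl)oxy]-6-methyloct-2-ynoate F5.
- Pd(PPh3)4-catalysed hydrostannation with Bu3SnH adds hydrogen and tin syn with tin on the ester-bearing carbon, giving methyl (2E,6R)-8-[(tert-butyldimethylsilyl)oxy]-6-methyl-2-(tributylstannyl)oct-2-enoate F6, in which ester and chain are cis.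
- I2 in CH2Cl2 replaces tin by iodine with retention, giving methyl (2E,6R)-8-[(tert-butyldimethylsilyl)oxy]-2-iodo-6-methyloct-2-enoate F7.
- Negishi coupling with Me3SiCH2ZnCl (from Me3SiCH2MgCl and ZnCl2, Pd(PPh3)4, THF) gives 17 with retention. This route also bypasses step 8.

Further compounds

F1 | step 14 | {(2S,3R)-2-methyl-3-[(3E)-3-methyl-5-(phenylsulfonyl)pent-3-en-1-yl]oxiran-2-yl}methanol | OC[C@]1(C)O[C@@H]1CC/C(C)=C/CS(=O)(=O)c1ccccc1
F2 | step 14 | tert-butyl({(2S,3R)-2-methyl-3-[(3E)-3-methyl-5-(phenylsulfonyl)pent-3-en-1-yl]oxiran-2-yl}methoxy)dimethylsilane | CC(C)(C)[Si](C)(C)OC[C@]1(C)O[C@@H]1CC/C(C)=C/CS(=O)(=O)c1ccccc1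
F3 | step 14 | tert-butyl({(2S,3R)-3-[(3E,7E,11R)-13-[(tert-butyldimethylsilyl)oxy]-3,11-dimethyl-5-(phenylsulfonyl)-7-[(trimethylsilyl)methyl]trideca-3,7-dien-1-yl]-2-methyloxiran-2-yl}methoxy)dimethylsilane (both epimers at the sulfone carbon) | CC(C)(C)[Si](C)(C)OC[C@]1(C)O[C@@H]1CC/C(C)=C/C(C/C(C[Si](C)(C)C)=C\CC[C@@H](C)CCO[Si](C)(C)C(C)(C)C)S(=O)(=O)c1ccccc1
F4 | step 9 | tert-butyldimethyl{[(3R)-3-methylhept-6-yn-1-yl]oxy}silane | C#CCC[C@@H](C)CCO[Si](C)(C)C(C)(C)C
F5 | step 9 | methyl (6R)-8-[(tert-butyldimethylsilyl)oxy]-6-methyloct-2-ynoate | COC(=O)C#CCC[C@@H](C)CCO[Si](C)(C)C(C)(C)C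
F6 | step 9 | methyl (2E,6R)-8-[(tert-butyldimethylsilyl)oxy]-6-methyl-2-(tributylstannyl)oct-2-enoate | COC(=O)/C(=C\CC[C@@H](C)CCO[Si](C)(C)C(C)(C)C)[Sn](CCCC)(CCCC)CCCC
F7 | step 9 | methyl (2E,6R)-8-[(tert-butyldimethylsilyl)oxy]-2-iodo-6-methyloct-2-enoate | COC(=O)/C(I)=C\CC[C@@H](C)CCO[Si](C)(C)C(C)(C)C
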